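The earlier runs and the new flask were computed from invented constants; scatter was added.

**The question.** How much Q, the product, did the dawn run make by 25 min, with the catalyst G at 0.400 of its dusk charge? And what power of X, the substrate, did the first rate follow?

common to all: J 0.360 M
- dusk: X 0.120 M; G 6.00 × 10⁻⁴ M
- midnight: X 0.180 M; G 6.00 × 10⁻⁴ M
- dawn: X 0.120 M; G 2.40 × 10⁻⁴ M; time 25 min

| dusk run: time / min | dusk run: [Q] / M | midnight run: time / min | midnight run: [Q] / M |
|---|---|---|---|
| 1.9 | 0.0428 | 1.9 | 0.0540 |
| 5.8 | 0.0601 | 5.8 | 0.0754 |
| 11 | 0.0678 | 11 | 0.0834 |
| 17 | 0.0705 | 17 | 0.0862 |
| 25 | 0.0724 | 25 | 0.0888 |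

(scatter of a reading: 4 × 10⁻⁴ M)

- Overall: X + J -> Q, with G as catalyst.
- Constant volume, constant temperature.
- The analysis sees a species whether free or bound.
- "The second partner" is J.
- An order is taken over about fifteen percent of the charge, up and down.

* the power of [X] that the first rate follows, about the charge of the dusk run; measure it at two percent of X made into Q (one fixed amount of Q, the same in the runs compared)
* Q in the dawn run at 25 min, as a share of the X charged

**The balance.** In the dusk run X was the limiting reagent by charge, 0.120 M against 0.360 M of the reagent J. Yet the dusk run still held 0.0476 M of X at its last reading. Its mean rate went from 0.0225 M/min up to the first reading to 2.38 × 10⁻⁴ M/min between the last two readings, a drop by a factor of 94.8, while X fell by a factor of 2.52. So something besides X slowed the flask.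

**The yardstick.** The dusk run gave 0.925 for the exposure E, the natural log of X charged over X left. It counts time constants of X as if X were first-order. The readings at 1.9 min, a rough stand-in for the first rates, gave me an order of 0.573. The midnight E was 0.680, lower, so I used E between runs of equal X charge.

**Two ways.** If the stop ran on wall-clock time, E scaled with G. Dawn then had E of 0.370, a share of 30.9%. If the stop counted turnovers, dawn at 25 min matched dusk at 10.0 min, and the nearest dusk reading, at 11 min, is 56.5% of X.

The midnight run split them. It had the dusk charge of G, so a stop at a fixed count of turnovers gave it the dusk Q. Yet its last reading was 1.23 times the dusk one. I trusted the wall clock.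

**The forecast.** It gave 0.6 and 41%, saying “The runs can't separate these”. My 30.9% stood lower.

**The result.** The flask gave 0.60 and 31.9%.

    G + X ⇌ GX, settled at all times (6.830 /M)
    GX + J → Q + G + L (648.0 /M/min)
    G + X → Wy + X (0.4206 /M/min)
    2 J → Ze (2.364 /M/min)

The dawn exposure came to 0.384, which is 0.415 of the E read at dusk, close to the G ratio of 0.400. The wall clock was the conversion of J into Ze, a step that does not involve G. In the dawn run without that step, Q reached 99.5% of the X charged, an exposure of 5.30 against 0.384.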